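Ring C is disconnected at O1–C2 and C3–C4, the two bonds that flank the C3 methylene. Because C2 carries the electron-rich ring B and C4 stands at the aldehyde oxidation level, the atoms C4, C4a, C8a and O1 can be supplied by a ring A salicylaldehyde dimethyl acetal (a latent 4-methoxy ortho-quinone methide) and C2–C3 by a ring B styrene. A single chiral-acid-catalysed inverse-demand oxa-Diels–Alder reaction joins the two prenylated halves, closes ring C and sets C2. The diene precursor is a 4,6-diprenyl-2-(dimethoxymethyl)phenol; O7 and O4' are masked as silyl ethers so that the benzylic acetal is the only acetal the acid can ionise.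

Key step: step 7

Remark: which enantiomer of the acid favours 2S cannot be assigned in advance and is to be established on the first run; the 2,4-cis adduct is drawn for 11, although either C4 epimer serves. Prenyl = 3-methylbut-2-en-1-yl; TBS = tert-butyldimethylsilyl.

Step 1
Reactants: 1 2,4-dihydroxybenzaldehyde; 2 prenyl bromide
Product: 3 2,4-dihydroxy-3,5-bis(3-methylbut-2-en-1-yl)benzaldehyde
Conditions: 2 (2.5 equiv), 10% aq KOH, 0 °C → rt; acidic work-up
Reagents that add atoms: none
Why: Phenoxide C-alkylation in water, where hydrogen bonding to the oxygens steers the allylic bromide to carbon; C3 and C5 are the only ring carbons ortho or para to the phenoxide oxygens and both are wanted, so mono-prenylated material can be recycled and O-prenyl ethers removed by chromatography, the step being expected to be modest in efficiency but dependable.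

Step 2
Reactants: 3 2,4-dihydroxy-3,5-bis(3-methylbut-2-en-1-yl)benzaldehyde
Product: 4 4-(tert-butyldimethylsilyloxy)-2-hydroxy-3,5-bis(3-methylbut-2-en-1-yl)benzaldehyde
Conditions: TBSCl (1.1 equiv), imidazole (2.2 equiv), DMF, 0 °C → rt
Reagents that add atoms: tert-butyldimethylsilyl chloride, CC(C)(C)[Si](C)(C)Cl
Why: Phenol silylation, selective for the C4 hydroxyl because the C2 hydroxyl is locked in a hydrogen bond to the formyl group and is the less acidic of the two.

Step 3
Reactants: 4 4-(tert-butyldimethylsilyloxy)-2-hydroxy-3,5-bis(3-methylbut-2-en-1-yl)benzaldehyde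
Product: 5 5-(tert-butyldimethylsilyloxy)-2-(dimethoxymethyl)-4,6-bis(3-methylbut-2-en-1-yl)phenol
Conditions: HC(OMe)3 (5 equiv), pyridinium p-toluenesulfonate (5 mol %), MeOH, rt; Et3N, concentration; used without chromatography
Reagents that add atoms: trimethyl orthoformate, COC(OC)OC; methanol, CO
Why: Acid-catalysed acetalisation driven by the orthoformate as dehydrating agent; the weak pyridinium acid should spare the aryl silyl ether and the prenyl groups, and the labile free-phenol acetal is kept basic and used crude.

Step 4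
Reactants: 6 4-hydroxybenzaldehyde; 2 prenyl bromide
Product: 7 4-hydroxy-3-(3-methylbut-2-en-1-yl)benzaldehyde
Conditions: 2 (0.9 equiv), 10% aq KOH, 0 °C → rt; acidic work-up
Reagents that add atoms: none
Why: The same aqueous phenoxide C-alkylation on a para-blocked phenol, so that only the ortho carbon can be alkylated, with the bromide as limiting reagent to hold back the 3,5-diprenyl by-product.

Step 5
Reactants: 7 4-hydroxy-3-(3-methylbut-2-en-1-yl)benzaldehyde
Product: 8 4-(tert-butyldimethylsilyloxy)-3-(3-methylbut-2-en-1-yl)benzaldehyde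
Conditions: TBSCl (1.2 equiv), imidazole (2.5 equiv), DMF, rt
Reagents that add atoms: tert-butyldimethylsilyl chloride, CC(C)(C)[Si](C)(C)Cl
Why: Routine phenol silylation, which also removes the acidic proton before the ylide step.

Step 6
Reactants: 8 4-(tert-butyldimethylsilyloxy)-3-(3-methylbut-2-en-1-yl)benzaldehyde
Product: 9 tert-butyldimethyl[2-(3-methylbut-2-en-1-yl)-4-vinylphenoxy]silane
Conditions: Ph3PCH3Br (1.3 equiv), NaN(SiMe3)2 (1.25 equiv), THF, 0 °C → rt
Reagents that add atoms: methyltriphenylphosphonium bromide, C[P+](c1ccccc1)(c1ccccc1)c1ccccc1.[Br-]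
Why: Wittig methylenation with the non-stabilised ylide, which should convert the aldehyde into the terminal olefin without touching the aryl silyl ether or the prenyl group.

Step 7
Reactants: 5 5-(tert-butyldimethylsilyloxy)-2-(dimethoxymethyl)-4,6-bis(3-methylbut-2-en-1-yl)phenol; 9 tert-butyldimethyl[2-(3-methylbut-2-en-1-yl)-4-vinylphenoxy]silane
Product: 11 (2S,4S)-7,4'-bis(tert-butyldimethylsilyloxy)-4-methoxy-6,8,3'-tris(3-methylbut-2-en-1-yl)flavan (2,4-cis), via 4-methoxy ortho-quinone methide 10 (not isolated)
Conditions: 9 (2.5 equiv), 3,3'-bis(2,4,6-triisopropylphenyl)-1,1'-binaphthyl-2,2'-diyl N-triflylphosphoramide (10 mol %; the enantiomer that gives the 2S configuration), 5 Å molecular sieves, toluene, slow addition of 5, −60 → −30 °C; Et3N quench at low temperature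
Reagents that add atoms: none
Why: Proposed new method: the strong chiral Brønsted acid should protonate one acetal oxygen of 5 and expel methanol to give the O-protonated form of ortho-quinone methide 10, an aryl-stabilised oxocarbenium ion held to the phosphoramide anion as a contact ion pair through the C8a hydroxyl. The terminal CH2 of styrene 9 attacks C4 (new C3–C4 bond) and O1 then collapses on the para-silyloxy-stabilised benzylic cation at C2 (new O1–C2 bond), an asynchronous inverse-demand oxa-[4+2] addition that closes the six-membered ring C with the aryl group necessarily on C2. The closest known reactions are the achiral-acid [4+2] addition of salicylaldehyde acetals to styrenes, which gives 2,4-cis 4-alkoxy-2-arylchromans, and the chiral-acid-catalysed cycloadditions of ortho-quinone methides with styrenes and of acetal-derived oxocarbenium ions with vinyl ethers; transferring the enantiocontrol to this alkoxy variant with a styrene is the untested part. C2 should be set by the chiral anion, whose 3,3'-aryl walls shield one face of the bound cation, while C4 follows from the endo placement of the aryl group and is of no consequence because it is oxidised later. The step needs the styrene to outcompete the three prenyl olefins and the ortho-prenyl phenol to resist cyclisation: the conjugated, para-oxygenated terminal olefin, used in excess, is the most nucleophilic π bond present, and the low temperature together with the far greater basicity of the acetal oxygen should keep the acid away from the trisubstituted olefins.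

Step 8
Reactants: 11 (2S,4S)-7,4'-bis(tert-butyldimethylsilyloxy)-4-methoxy-6,8,3'-tris(3-methylbut-2-en-1-yl)flavan
Product: 12 (2S)-7,4'-bis(tert-butyldimethylsilyloxy)-6,8,3'-tris(3-methylbut-2-en-1-yl)flavan-4-ol (C4 epimers)
Conditions: TsOH·H2O (10 mol %), THF/H2O (4:1), rt → 40 °C
Reagents that add atoms: water, O
Why: Acid-catalysed SN1 solvolysis: the C4 methyl ether is benzylic to a ring activated by O1 (ortho) and O7 (para), so catalytic acid in a large excess of water should exchange methoxy for hydroxy through the stabilised C4 cation while the aryl silyl ethers, the prenyl groups and C2 are left alone.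

Step 9
Reactants: 12 (2S)-7,4'-bis(tert-butyldimethylsilyloxy)-6,8,3'-tris(3-methylbut-2-en-1-yl)flavan-4-ol
Product: 13 (2S)-7,4'-bis(tert-butyldimethylsilyloxy)-6,8,3'-tris(3-methylbut-2-en-1-yl)flavanone
Conditions: Dess–Martin periodinane (1.3 equiv), NaHCO3, CH2Cl2, 0 °C → rt
Reagents that add atoms: none
Why: Dess–Martin oxidation of the secondary benzylic alcohol under buffered, non-enolising conditions should convert both C4 epimers into one ketone, spare the trisubstituted olefins and leave the C2 stereocentre untouched.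

Step 10
Reactants: 13 (2S)-7,4'-bis(tert-butyldimethylsilyloxy)-6,8,3'-tris(3-methylbut-2-en-1-yl)flavanone
Product: 14 (2S)-7,4'-dihydroxy-6,8,3'-tris(3-methylbut-2-en-1-yl)flavanone
Conditions: Bu4NF (2.5 equiv), AcOH (3 equiv), THF, 0 °C
Reagents that add atoms: none
Why: Fluoride-mediated cleavage of the two aryl silyl ethers, buffered with acetic acid so that no free phenoxide persists and the base-induced ring opening to the chalcone that would racemise C2 is avoided; the prenyl groups and the ketone are inert.

Compound list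
1 | 2,4-dihydroxybenzaldehyde | O=Cc1ccc(O)cc1O | starting material
2 | prenyl bromide (1-bromo-3-methylbut-2-ene) | CC(C)=CCBr | starting material
3 | 2,4-dihydroxy-3,5-bis(3-methylbut-2-en-1-yl)benzaldehyde | O=Cc1cc(CC=C(C)C)c(O)c(CC=C(C)C)c1O | intermediate
4 | 4-(tert-butyldimethylsilyloxy)-2-hydroxy-3,5-bis(3-methylbut-2-en-1-yl)benzaldehyde | O=Cc1cc(CC=C(C)C)c(O[Si](C)(C)C(C)(C)C)c(CC=C(C)C)c1O | intermediate
5 | 5-(tert-butyldimethylsilyloxy)-2-(dimethoxymethyl)-4,6-bis(3-methylbut-2-en-1-yl)phenol | COC(OC)c1cc(CC=C(C)C)c(O[Si](C)(C)C(C)(C)C)c(CC=C(C)C)c1O | intermediate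
6 | 4-hydroxybenzaldehyde | O=Cc1ccc(O)cc1 | starting material
7 | 4-hydroxy-3-(3-methylbut-2-en-1-yl)benzaldehyde | O=Cc1ccc(O)c(CC=C(C)C)c1 | intermediate
8 | 4-(tert-butyldimethylsilyloxy)-3-(3-methylbut-2-en-1-yl)benzaldehyde | O=Cc1ccc(O[Si](C)(C)C(C)(C)C)c(CC=C(C)C)c1 | intermediate
9 | tert-butyldimethyl[2-(3-methylbut-2-en-1-yl)-4-vinylphenoxy]silane | C=Cc1ccc(O[Si](C)(C)C(C)(C)C)c(CC=C(C)C)c1 | intermediate
10 | 4-methoxy ortho-quinone methide, 3-(tert-butyldimethylsilyloxy)-6-(methoxymethylidene)-2,4-bis(3-methylbut-2-en-1-yl)cyclohexa-2,4-dien-1-one (reacts as its O-protonated ion pair; not isolated) | COC=C1C=C(CC=C(C)C)C(O[Si](C)(C)C(C)(C)C)=C(CC=C(C)C)C1=O | intermediate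
11 | (2S,4S)-7,4'-bis(tert-butyldimethylsilyloxy)-4-methoxy-6,8,3'-tris(3-methylbut-2-en-1-yl)flavan (2,4-cis) | CC(C)=CCc1cc([C@@H]2C[C@H](OC)c3cc(CC=C(C)C)c(O[Si](C)(C)C(C)(C)C)c(CC=C(C)C)c3O2)ccc1O[Si](C)(C)C(C)(C)C | intermediate
12 | (2S)-7,4'-bis(tert-butyldimethylsilyloxy)-6,8,3'-tris(3-methylbut-2-en-1-yl)flavan-4-ol (C4 epimers) | CC(C)=CCc1cc([C@@H]2CC(O)c3cc(CC=C(C)C)c(O[Si](C)(C)C(C)(C)C)c(CC=C(C)C)c3O2)ccc1O[Si](C)(C)C(C)(C)C | intermediate
13 | (2S)-7,4'-bis(tert-butyldimethylsilyloxy)-6,8,3'-tris(3-methylbut-2-en-1-yl)flavanone | CC(C)=CCc1cc([C@@H]2CC(=O)c3cc(CC=C(C)C)c(O[Si](C)(C)C(C)(C)C)c(CC=C(C)C)c3O2)ccc1O[Si](C)(C)C(C)(C)C | intermediate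
14 | (2S)-7,4'-dihydroxy-6,8,3'-tris(3-methylbut-2-en-1-yl)flavanone | CC(C)=CCc1cc([C@@H]2CC(=O)c3cc(CC=C(C)C)c(O)c(CC=C(C)C)c3O2)ccc1O | target

Total step count: 10. Longest linear sequence: 7 steps (steps 1, 2, 3, 7, 8, 9, 10).

Steps most likely to fail

1. Step 7 (proposed new method). The chiral anion may not discriminate the two faces of the loosely bound alkoxy-substituted cation well enough, and the styrene may be lost to cationic oligomerisation. The fallback uses known chemistry and sets out from 5 and 9. The cycloaddition is run with an achiral acid (diphenyl hydrogen phosphate, 10 mol %, CH2Cl2, −40 °C), the established racemic version, to give racemic 2,4-cis 4-methoxyflavan F1. The conditions of steps 8 and 9 then give racemic flavan-4-ol F2 and racemic flavanone F3. F3 is resolved kinetically by asymmetric transfer hydrogenation (RuCl(p-cymene)[(R,R)-TsDPEN], where TsDPEN is N-tosyl-1,2-diphenylethylenediamine, HCO2H/Et3N, rt), a known resolution of racemic flavanones in which one enantiomer is reduced to its 2,4-cis alcohol. By the usual aryl ketone model this catalyst should deliver the 4R alcohol and so consume the 2R ketone as (2R,4R)-flavan-4-ol F4, leaving the 2S ketone, which is 13. The (S,S)-catalyst is taken if the sense proves opposite. After chromatographic separation the route is rejoined at 13.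

2. Step 8. The C4 cation may lose H3 instead of adding water (elimination towards the flav-3-ene) or be captured by an arene of a second molecule. The fallback sets out from 11 and oxidises the activated benzylic methyl ether directly with DDQ in CH2Cl2/pH 7 buffer at 0 °C. Hydride abstraction from C4, addition of water to the resulting oxocarbenium ion to give the 4-methoxyflavan-4-ol hemiketal F5 (not isolated) and loss of methanol should give the ketone. The route is rejoined at 13, so step 9 is bypassed as well.

3. Step 1. O-alkylation competes with C-alkylation and the second prenylation may stay incomplete, so throughput may be low and separation laborious. The fallback sets out from 1 and fixes both positions by halogenation and cross-coupling. Bromination (Br2, 2 equiv, AcOH, rt) gives 3,5-dibromo-2,4-dihydroxybenzaldehyde F6. Both phenols are protected (MOMCl, i-Pr2NEt, CH2Cl2) to give 3,5-dibromo-2,4-bis(methoxymethoxy)benzaldehyde F7. Twofold Stille coupling with tributyl(3-methylbut-2-en-1-yl)stannane (Pd(PPh3)4, DMF, 95 °C) gives 2,4-bis(methoxymethoxy)-3,5-diprenylbenzaldehyde F8. Acidic methanolysis (HCl, MeOH, rt) removes both acetals and rejoins the route at 3.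

Further compounds
F1 | step 7 | racemic 2,4-cis-7,4'-bis(tert-butyldimethylsilyloxy)-4-methoxy-6,8,3'-tris(3-methylbut-2-en-1-yl)flavan | CC(C)=CCc1cc(C2CC(OC)c3cc(CC=C(C)C)c(O[Si](C)(C)C(C)(C)C)c(CC=C(C)C)c3O2)ccc1O[Si](C)(C)C(C)(C)C
F2 | step 7 | racemic 7,4'-bis(tert-butyldimethylsilyloxy)-6,8,3'-tris(3-methylbut-2-en-1-yl)flavan-4-ol | CC(C)=CCc1cc(C2CC(O)c3cc(CC=C(C)C)c(O[Si](C)(C)C(C)(C)C)c(CC=C(C)C)c3O2)ccc1O[Si](C)(C)C(C)(C)C
F3 | step 7 | racemic 7,4'-bis(tert-butyldimethylsilyloxy)-6,8,3'-tris(3-methylbut-2-en-1-yl)flavanone | CC(C)=CCc1cc(C2CC(=O)c3cc(CC=C(C)C)c(O[Si](C)(C)C(C)(C)C)c(CC=C(C)C)c3O2)ccc1O[Si](C)(C)C(C)(C)C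
F4 | step 7 | (2R,4R)-7,4'-bis(tert-butyldimethylsilyloxy)-6,8,3'-tris(3-methylbut-2-en-1-yl)flavan-4-ol | CC(C)=CCc1cc([C@H]2C[C@@H](O)c3cc(CC=C(C)C)c(O[Si](C)(C)C(C)(C)C)c(CC=C(C)C)c3O2)ccc1O[Si](C)(C)C(C)(C)C
F5 | step 8 | (2S)-7,4'-bis(tert-butyldimethylsilyloxy)-4-methoxy-6,8,3'-tris(3-methylbut-2-en-1-yl)flavan-4-ol (hemiketal, not isolated) | CC(C)=CCc1cc([C@@H]2CC(O)(OC)c3cc(CC=C(C)C)c(O[Si](C)(C)C(C)(C)C)c(CC=C(C)C)c3O2)ccc1O[Si](C)(C)C(C)(C)C
F6 | step 1 | 3,5-dibromo-2,4-dihydroxybenzaldehyde | O=Cc1cc(Br)c(O)c(Br)c1O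
F7 | step 1 | 3,5-dibromo-2,4-bis(methoxymethoxy)benzaldehyde | O=Cc1cc(Br)c(OCOC)c(Br)c1OCOC
F8 | step 1 | 2,4-bis(methoxymethoxy)-3,5-bis(3-methylbut-2-en-1-yl)benzaldehyde | O=Cc1cc(CC=C(C)C)c(OCOC)c(CC=C(C)C)c1OCOC
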